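- Late in the red run the target is still climbing nearly in a straight line. Between 30.0 min and 180 min the target gains 0.00111 min⁻¹, as a fraction of the charge, scatter included.
- The start reads slower. Over its first 30.0 min the red run averages 6.67 × 10⁻⁴ min⁻¹, less than the later rate. That may be a slow start (induction period), but it rests on one reading with a scatter of 1 percentage point.
- We take the rate as proportional to the second catalyst. By that reckoning oak runs at 5.53 × 10⁻⁴ min⁻¹ at 15 °C.
- The amber run's last reading, scaled the same way, gives 6.94 × 10⁻⁵ min⁻¹ at −15 °C. As a reading, that is slower by a factor of 7.97.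
- Larch's cold stretch at −10 °C is warmer than amber. At the scaled amber rate, our reckoning gives that stretch 0.174 % of the charge, beside a scatter of 1 point.
- So we count hot minutes. The hot share is the minutes spent at the upper temperature over elm's minutes. For larch the hot share is 0.688.
- We commit to a ratio, not a level: larch stands at that share of elm, provided the rate does not sag.

| flask | substrate | gas | free catalyst | second catalyst | temperature | remark | time |
|---|---|---|---|---|---|---|---|
| amber | 0.40 M | 32 mM (held) | 0.68 mM | 1 mM | −15 °C | run made earlier |  |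
| red | 0.40 M | 32 mM (held) | 0.68 mM | 4 mM | 15 °C | run made earlier |  |
| ochre | 0.40 M | 32 mM (held) | 1.4 mM | 2 mM | −15 °C | run made earlier |  |
| elm | 0.40 M | 32 mM (held) | 0.68 mM | 2.0 mM | 40 °C |  | 80 min |
| oak | 0.40 M | 32 mM (held) | 0.68 mM | 2.0 mM | 15 °C |  | 80 min |
| ash | 0.40 M | 32 mM (held) | 0.68 mM | 2.0 mM | −10 °C |  | 80 min |
| larch | 0.40 M | 32 mM (held) | 0.68 mM | 2.0 mM |  | at −10 °C until 25 min, from then on at 40 °C | 80 min |

| amber: time / min | amber: target / % | red: time / min | red: target / % | ochre: time / min | ochre: target / % |
|---|---|---|---|---|---|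
| 150 | 0.2 | 30.0 | 2.0 | 60.0 | 1.8 |
| 300 | 1.5 | 60.0 | 5.2 | 180 | 0.8 |
| 480 | 0.1 | 90.0 | 6.4 | 300 | 0.9 |
| 600 | 0 | 150 | 13.3 | 480 | 1.4 |
| 720 | 2.5 | 180 | 18.6 | 720 | 5.9 |

(scatter of a reading: 1 percentage point)

- at the start none of the gas is in solution

* the flask that comes out highest in amount of target, in percent of the substrate charged, or "all alike" when all lie within 1.5 percentage points (elm / oak / ash / larch / all alike)
* target at the end, in percent of the substrate charged, elm
* target at the end, in percent of the substrate charged, oak
* target at the end, in percent of the substrate charged, ash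
* target at the end, in percent of the substrate charged, larch

- The forecast says elm, with elm 28 %, oak 3.8 %, ash 0.3 % and larch 20 %. For elm it starts from 0.4 percent per minute, “less substrate depletion and possible catalyst loss”.
- The flasks give elm as highest, with elm 19.0 %, oak 3.07 %, ash 0.120 % and larch 13.2 %.

    substrate + free catalyst ⇌ free catalyst + intermediate (K = 0.460, k = 24.7 L mol⁻¹ min⁻¹, Ea = 40.0 kJ mol⁻¹, ΔH = −9.00 kJ mol⁻¹)
    reagent + second catalyst + intermediate → second catalyst + target (k = 264 L² mol⁻² min⁻¹, Ea = 50.0 kJ mol⁻¹)
    gas ⇌ reagent, rate k3*(csat - [reagent]) (kL = 0.586 min⁻¹)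
    intermediate → side product (k = 0.0111 min⁻¹, Ea = 104 kJ mol⁻¹)
    substrate + reagent → uncatalysed product (k = 0.0246 L mol⁻¹ min⁻¹, Ea = 56.0 kJ mol⁻¹)
    (constants at 40 °C)

- Larch stands at 0.695 of elm, against the hot share of 0.688. In elm, taking each step net, the intermediate is made 1.45 times as fast as it is used up at 22.6 min, but 0.760 times as fast at 80.0 min. Elm's intermediate stands at 17.8 % at 40.0 min and 14.5 % at 80.0 min. Elm read at 180 min has a hot share of 2.25, which gives 42.8 %, and that flask holds 36.0 %.

The readings are calculated with constants of no real substance, noise included.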